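Tuesday's run and Friday's run differ in one setting, the racemization catalyst, and at 6.00 h the excess of left-handed product reads 27.7% on Tuesday and 33.7% on Friday, from readings with a scatter of 1 percentage point. So the larger charge went with the larger excess, and the new flask has a smaller charge than either.

| flask | left-handed substrate | right-handed substrate | reagent | free catalyst | racemization catalyst | impurity | remark | time |
|---|---|---|---|---|---|---|---|---|
| Tuesday's | 0.30 M | 0.30 M | 3 equiv | 0.2 mol% | 5 mol% | 11 mM | run made earlier |  |
| Friday's | 0.30 M | 0.30 M | 3 equiv | 0.2 mol% | 7.9 mol% | 11 mM | run made earlier |  |
| flask | 0.30 M | 0.30 M | 3.00 equiv | 0.2 mol% | 3.6 mol% | 11 mM |  | 8.0 h |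

- Tuesday's (time / h: left-handed product / %, right-handed product / %): 1.50: 14.8, 7.5; 3.00: 26.6, 11.5; 5.00: 32.1, 17.9; 6.00: 34.3, 19.4
- Friday's (time / h: left-handed product / %, right-handed product / %): 0.500: 8.1, 0.7; 1.33: 12.9, 4.7; 3.00: 26.1, 9.7; 6.00: 37.5, 18.6

(each reading ± 1 percentage point)

- free catalyst is single-handed; left-handed substrate and right-handed substrate are mirror images of each other, charged as a racemate, each of them at the stated concentration
- the earlier runs were read with a standard deviation of 1 percentage point
- an excess is the difference of the two amounts in percent of their sum
- an excess is below zero if the other one leads

- left-handed product and right-handed product together, in percent of the left-handed substrate and right-handed substrate charged together, at 8.0 h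
- excess of left-handed product over right-handed product in the product at 8.0 h
- whether the exchange between left-handed substrate and right-handed substrate keeps pace with the reaction: how far the product's excess at 8.0 h gets from its value without exchange to its value with instant exchange (above 80% keeps pace, below 20% hardly takes part, else lags behind)

Two chemists read these runs differently. The first goes by the loading: exchange follows the racemization catalyst as charged, so the flask keeps 72.0% of Tuesday's exchange throughout, and she expects it to lag behind the reaction without dropping out.

The second writes a balance. Tuesday's run, Friday's run and the flask carry the same 11 mM of impurity, and he supposes that it destroys racemization catalyst one for one; this is his assumption, for the impurity was not varied in these runs. The loading counts on the left-handed substrate, so the flask's c(racemization catalyst) is 10.8 mM, less than c(impurity), which on his assumption makes the racemization catalyst the limiting reagent of that side reaction. The difference is −0.200 mM. This is the catalyst surplus: racemization catalyst charged minus impurity charged, the amount that outlasts the poisoning. It is 4.00 mM on Tuesday and 12.7 mM on Friday, so Friday's loading is 1.58 times Tuesday's but its surplus 3.17 times.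

The first chemist objects that the speed of the poisoning is unknown, and so it is. Still, I hold with the second: with the surplus below zero, I expect the exchange to stop early and hardly take part.

The forecast assumes poisoning too, yet reckons that “roughly 11 mM stays active” where my balance gives a surplus of −0.200 mM, and it gives 66% of product, an excess of 26%, and an exchange that hardly takes part.

The flask gives 60.3% of product at 8.0 h and an excess of 19.7%. Its exchange hardly takes part, getting 0.21% of the way to instant exchange.

    left-handed substrate + racemization catalyst ⇌ right-handed substrate + racemization catalyst, rate k1*[racemization catalyst]*[left-handed substrate] forward; the back reaction follows from the equilibrium constant (k = 0.00630 M⁻¹ s⁻¹)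
    racemization catalyst + impurity → spent catalyst (k = 2.70 M⁻¹ s⁻¹)
    left-handed product ⇌ right-handed product (k = 1.20 × 10⁻⁵ s⁻¹)
    reagent + free catalyst + left-handed substrate → free catalyst + left-handed product (k = 0.140 M⁻² s⁻¹)
    reagent + free catalyst + right-handed substrate → free catalyst + right-handed product (k = 0.0450 M⁻² s⁻¹)

In the flask, racemization catalyst is down to 0.484% of its charge at 0.800 h and stands at 0% at 8.00 h, while 0.200 mM of impurity remains, the size of the deficit. The first chemist's loading has its ground where the charge stands above c(impurity), and the neighbouring flask at 6.1 mol% stands there. Its surplus reckons to 7.30 mM, and at 8.00 h it holds 7.30 mM of racemization catalyst, 39.9% of its charge. That neighbour reaches 62.7% of product, with an excess of 27.2%, higher than the flask's 19.7%.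

(All runs were computed on assumed constants, noise included.)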